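## Retrosynthetic overview
1. Key disconnection, the ester O–C1(alkyl) bond: gentiside F ⇒ 2,3-dihydroxybenzoic acid + (S)-16-methyloctadec-1-yne + H2. The acid O–H adds anti-Markovnikov across C≡C and the product is saturated in the same pot, without protecting groups.
2. C2–C3 of the alkyne ⇒ acetylide + (S)-1-bromo-14-methylhexadecane (SN2).
3. C12–C13 of that bromide ⇒ (S)-2-methylbutyl Grignard + 1,12-dibromododecane (Cu-catalysed sp3–sp3 coupling).
4. The only stereocentre is bought in (S)-1-bromo-2-methylbutane and is never touched.
5. No ring is formed; the benzene ring comes with the acid.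

Assumption: the SMILES is read as (S)-16-methyloctadecyl 2,3-dihydroxybenzoate (15 CH2 between O and the stereocentre), and catalogue (S)-1-bromo-2-methylbutane of high ee is taken as the chirality source.

## Route

Step 1
Reactants: 1 (S)-1-bromo-2-methylbutane; 2 1,12-dibromododecane
Product: 4 (S)-1-bromo-14-methylhexadecane, via (S)-2-methylbutylmagnesium bromide 3 (not isolated)
Conditions: 1, Mg (1.2 equiv), THF, 45 °C; then added over 2 h to 2 (3 equiv), Li2CuCl4 (3 mol %), NMP (4 equiv), THF, −10 °C → rt; excess 2 removed by Kugelrohr distillation and reused; SiO2, hexane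
Reagents that add atoms: none
Why: This is a Kochi-type Cu-catalysed sp3–sp3 Kumada coupling of a primary Grignard with a primary bromide; slow addition into a threefold excess of cheap 2 keeps double coupling near or below 10 %, and the stereocentre sits β to magnesium, where neither Grignard formation nor coupling can touch it, so the (S) configuration of 1 is carried over unchanged.

Step 2
Reactants: 4 (S)-1-bromo-14-methylhexadecane; 5 lithium acetylide–ethylenediamine complex
Product: 6 (S)-16-methyloctadec-1-yne
Conditions: 5 (1.5 equiv), DMSO–THF (3:1), 10 °C → rt, 6 h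
Reagents that add atoms: none
Why: SN2 alkylation of an acetylide by an unhindered primary bromide in a dipolar aprotic medium is textbook terminal-alkyne synthesis; E2 is minor at room temperature and the remote stereocentre is inert to the base.

Step 3
Reactants: 6 (S)-16-methyloctadec-1-yne; 7 2,3-dihydroxybenzoic acid
Product: 9 gentiside F = (S)-16-methyloctadecyl 2,3-dihydroxybenzoate, via (Z)-enol ester 8 (not isolated)
Conditions: 7 (1.05 equiv), [Ru(η3-methallyl)2(dppb)] (2 mol %, from Ru(methallyl)2(cod) + 1,4-bis(diphenylphosphino)butane), toluene–2-MeTHF (4:1), Ar, 65 °C, 8 h; then H2 (30 bar), 70 °C, 16 h, same vessel; SiO2, hexane–EtOAc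
Reagents that add atoms: none
Why: Proposed new method: a net anti-Markovnikov reductive hydroacyloxylation of a terminal alkyne (RC≡CH + ArCO2H + H2 → RCH2CH2O2CAr) by one Ru precatalyst in one vessel, run on an unprotected catechol acid; 7 (pKa about 2.9, more than 10^6 times more acidic than its phenols) protonates off both methallyl ligands to give Ru(κ2-O2CAr)2(dppb); the alkyne tautomerises on Ru to the vinylidene Ru=C=CHR, whose electrophilic Cα (the former terminal carbon) is attacked by the bound carboxylate, so the new O–C1 bond can only form at the chain end, and protonolysis releases (Z)-enol ester 8; the Ru dicarboxylate/diphosphine left in solution is the type of complex that splits H2 heterolytically and hydrogenates chelating enol esters, so H2 pressure should convert 8 into 9 before this activated ester acylates a phenol or is trapped by the 2-OH; the phenols should stay out because the 2-OH is held in the salicylate hydrogen bond and neutral phenols are not expected to add to Ru vinylidenes under these conditions; no new stereocentre forms and remote C16 is untouched; the closest known reaction types are the Ru-vinylidene anti-Markovnikov addition of benzoic acids to 1-alkynes and, separately, Ru(carboxylate)2(diphosphine) hydrogenation of enol esters.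

## Compound list
1 | (S)-1-bromo-2-methylbutane | CC[C@H](C)CBr | starting material
2 | 1,12-dibromododecane | BrCCCCCCCCCCCCBr | starting material
3 | (S)-2-methylbutylmagnesium bromide | CC[C@H](C)C[Mg]Br | intermediate
4 | (S)-1-bromo-14-methylhexadecane | CC[C@H](C)CCCCCCCCCCCCCBr | intermediate
5 | lithium acetylide–ethylenediamine complex | [Li+].[C-]#C.NCCN | starting material
6 | (S)-16-methyloctadec-1-yne | CC[C@H](C)CCCCCCCCCCCCCC#C | intermediate
7 | 2,3-dihydroxybenzoic acid | OC(=O)c1cccc(O)c1O | starting material
8 | (1Z,16S)-16-methyloctadec-1-en-1-yl 2,3-dihydroxybenzoate | CC[C@H](C)CCCCCCCCCCCCC/C=C\OC(=O)c1cccc(O)c1O | intermediate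
9 | gentiside F, (S)-16-methyloctadecyl 2,3-dihydroxybenzoate | CC[C@H](C)CCCCCCCCCCCCCCCOC(=O)c1cccc(O)c1O | target

## Totals and risks
Total step count: 3. Longest linear sequence: 3.

**Risk 1, step 3 (the new step).**
- Possible failures: the catechol/salicylate unit chelates Ru and stops turnover; 8 is trapped by its own 2-OH; the homogeneous hydrogenation is too slow.
- The fallback uses known chemistry only. It sets out from 4 and comes back at 9.
- Bromide 4 with Mg in THF gives (S)-14-methylhexadecylmagnesium bromide F1.
- Ethylene oxide (CuI 5 mol %, −30 → 0 °C) opens to bromomagnesium (S)-16-methyloctadecan-1-olate F2. NH4Cl work-up then gives (S)-16-methyloctadecan-1-ol F3.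
- Mitsunobu esterification of F3 with unprotected 7 (PPh3, DIAD, THF, 0 °C → rt) gives 9. At 1:1 stoichiometry the carboxylic acid is the favoured pronucleophile.
- The total stays at 3 steps.

**Risk 2, step 1.**
- Possible failures: the mono-coupling is only statistically controlled, and 4 must be separated from excess 2 and from the doubly coupled hydrocarbon.
- The fallback uses a linker with two different ends. It sets out from 3 (made from 1) and comes back at 4.
- Commercial 12-bromododecan-1-ol F4 is deprotonated with MeMgCl (1.0 equiv, THF, 0 °C) to chloromagnesium 12-bromododecan-1-olate F5.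
- F5 is coupled with 3 (1.2 equiv, Li2CuCl4 cat.) to chloromagnesium (S)-14-methylhexadecan-1-olate F6. NH4Cl work-up gives (S)-14-methylhexadecan-1-ol F7, which is easily separated on silica.
- Appel bromination of F7 (CBr4, PPh3, CH2Cl2, 0 °C) returns 4.

**Risk 3, step 2.**
- Possible failures: the waxy bromide dissolves poorly in DMSO; competing E2; base-induced migration of the triple bond.
- The fallback builds the alkyne from two one-carbon units instead of an acetylide SN2. It sets out from 4 and comes back at 6.
- Bromide 4 is converted to (S)-14-methylhexadecylmagnesium bromide F1, which adds to DMF (THF, 0 °C) to give the bromomagnesium hemiaminal alkoxide F8.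
- Dilute HCl work-up releases (S)-15-methylheptadecanal F9.
- Seyferth–Gilbert homologation of F9 with the Ohira–Bestmann reagent (dimethyl (1-diazo-2-oxopropyl)phosphonate, K2CO3, MeOH, rt) gives 6.

## Further compounds
F1 | step 3 | (S)-14-methylhexadecylmagnesium bromide | CC[C@H](C)CCCCCCCCCCCCC[Mg]Br
F2 | step 3 | bromomagnesium (S)-16-methyloctadecan-1-olate | CC[C@H](C)CCCCCCCCCCCCCCCO[Mg]Br
F3 | step 3 | (S)-16-methyloctadecan-1-ol | CC[C@H](C)CCCCCCCCCCCCCCCO
F4 | step 1 | 12-bromododecan-1-ol (bought) | OCCCCCCCCCCCCBr
F5 | step 1 | chloromagnesium 12-bromododecan-1-olate | Cl[Mg]OCCCCCCCCCCCCBr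
F6 | step 1 | chloromagnesium (S)-14-methylhexadecan-1-olate | CC[C@H](C)CCCCCCCCCCCCCO[Mg]Cl
F7 | step 1 | (S)-14-methylhexadecan-1-ol | CC[C@H](C)CCCCCCCCCCCCCO
F8 | step 2 | bromomagnesium (15S)-1-(dimethylamino)-15-methylheptadecan-1-olate (DMF adduct) | CC[C@H](C)CCCCCCCCCCCCCC(O[Mg]Br)N(C)C
F9 | step 2 | (S)-15-methylheptadecanal | CC[C@H](C)CCCCCCCCCCCCCC=O
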